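**Retrosynthetic overview**
1. The only ring, the 14-membered lactone, is closed last in the skeleton-building sequence (C1 acid onto C13–OH); after it come only C3 carbinol → ketone and desilylation.
2. The C10–C11 diene bond is cut by a Suzuki–Miyaura coupling between a 2-bromoalkene (C1–C10) and a (Z)-alkenylboronate (C11–C13).
3. The C6 methyl enol ether comes from an (E)-alkenyl iodide by copper-catalysed C–O coupling, and the iodide from alkoxide-directed syn-hydrozirconation of a C6≡C7 alkyne.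
4. The C5–C6 bond is cut into a C6–C10 acetylide and a C1–C5 2,2-disubstituted epoxide, so three fragments of comparable size converge.
5. Stereocontrol: C8 by Evans alkylation, C2 by Evans syn-aldol, C4 by hydroxyl-directed epoxidation, C13 by catalytic asymmetric ethylzinc addition; both ring olefins come from stereospecific metalations.

Assumption: C1–C13 denote the macrolide backbone (C1 = lactone carbonyl, C13 = carbon bearing ethyl); TES = triethylsilyl, TBDPS = tert-butyldiphenylsilyl, pin = pinacolato; the oxazolidinone auxiliary and silyl groups are treated as reagents.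

**Step 1**
Reactants: 1 propanoyl chloride
Product: 2 (4R)-4-benzyl-3-propanoyl-1,3-oxazolidin-2-one
Conditions: (R)-4-benzyl-1,3-oxazolidin-2-one, Et3N, DMAP (cat.), CH2Cl2, 0 °C → rt
Reagents that add atoms: (R)-4-benzyl-1,3-oxazolidin-2-one O=C1N[C@H](Cc2ccccc2)CO1
Why: DMAP-catalysed N-acylation of the oxazolidinone by the acid chloride loads the Evans auxiliary that controls both later enolate reactions.

**Step 2**
Reactants: 2 (4R)-4-benzyl-3-propanoyl-1,3-oxazolidin-2-one; 3 2,3-dibromoprop-1-ene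
Product: 5 (4R)-4-benzyl-3-[(2S)-4-bromo-2-methylpent-4-enoyl]-1,3-oxazolidin-2-one, via sodium Z-enolate 4 (not isolated)
Conditions: NaN(SiMe3)2, THF, −78 °C; then 3, −78 → −40 °C
Reagents that add atoms: none
Why: In this Evans asymmetric alkylation the chelated Z-enolate is attacked by the allylic bromide on the face opposite the benzyl group, which sets the future C8 as S while the vinylic bromide stays inert.

**Step 3**
Reactants: 5 (4R)-4-benzyl-3-[(2S)-4-bromo-2-methylpent-4-enoyl]-1,3-oxazolidin-2-one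
Product: 6 (2S)-4-bromo-2-methylpent-4-en-1-ol
Conditions: LiBH4, H2O (1 equiv), Et2O, 0 °C
Reagents that add atoms: none
Why: Reductive cleavage of the N-acyl oxazolidinone by LiBH4 gives the primary alcohol without touching the stereocentre or the bromoalkene.

**Step 4**
Reactants: 6 (2S)-4-bromo-2-methylpent-4-en-1-ol
Product: 7 (2S)-4-bromo-2-methylpent-4-enal
Conditions: Dess–Martin periodinane, CH2Cl2, 0 °C → rt (kept in solution)
Reagents that add atoms: none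
Why: Dess–Martin oxidation is mild enough to give the α-branched aldehyde without epimerisation.

**Step 5**
Reactants: 7 (2S)-4-bromo-2-methylpent-4-enal
Product: 8 (3S)-5-bromo-3-methylhex-5-en-1-yne
Conditions: dimethyl (1-diazo-2-oxopropyl)phosphonate, K2CO3, MeOH, 0 °C → rt
Reagents that add atoms: dimethyl (1-diazo-2-oxopropyl)phosphonate COP(=O)(OC)C(=[N+]=[N-])C(C)=O
Why: The Ohira–Bestmann variant of the Seyferth–Gilbert homologation turns the aldehyde into the terminal alkyne (C6) under weakly basic conditions that preserve the α-stereocentre.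

**Step 6**
Reactants: 9 2-methylidenepropane-1,3-diol
Product: 10 2-(TBDPS-oxymethyl)prop-2-en-1-ol
Conditions: t-BuPh2SiCl (1 equiv), imidazole, THF, 0 °C, diol in threefold excess
Reagents that add atoms: tert-butyl(chloro)diphenylsilane CC(C)(C)[Si](Cl)(c1ccccc1)c1ccccc1
Why: Statistical monosilylation of the symmetrical diol with excess diol gives the mono-ether cleanly.

**Step 7**
Reactants: 10 2-(TBDPS-oxymethyl)prop-2-en-1-ol
Product: 11 2-(TBDPS-oxymethyl)prop-2-enal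
Conditions: MnO2, CH2Cl2, rt
Reagents that add atoms: none
Why: MnO2 selectively oxidises the allylic alcohol to the α-substituted acrolein.

**Step 8**
Reactants: 2 (4R)-4-benzyl-3-propanoyl-1,3-oxazolidin-2-one; 11 2-(TBDPS-oxymethyl)prop-2-enal
Product: 13 (4R)-4-benzyl-3-[(2R,3R)-3-hydroxy-2-methyl-4-(TBDPS-oxymethyl)pent-4-enoyl]-1,3-oxazolidin-2-one, via dibutylboron Z-enolate 12 (not isolated)
Conditions: Bu2BOTf, i-Pr2NEt, CH2Cl2, −78 → 0 °C; then 11, −78 → 0 °C; pH 7 buffer, MeOH, H2O2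
Reagents that add atoms: none
Why: The Evans syn-aldol reaction through a closed Zimmerman–Traxler transition state of the Z-boron enolate sets C2 as R and the C3 carbinol syn to it (3R).

**Step 9**
Reactants: 13 (4R)-4-benzyl-3-[(2R,3R)-3-hydroxy-2-methyl-4-(TBDPS-oxymethyl)pent-4-enoyl]-1,3-oxazolidin-2-one
Product: 14 (4R)-4-benzyl-3-{(2R,3R)-3-hydroxy-2-methyl-3-[(2R)-2-(TBDPS-oxymethyl)oxiran-2-yl]propanoyl}-1,3-oxazolidin-2-one
Conditions: VO(acac)2 (5 mol%), t-BuOOH, CH2Cl2, 0 °C → rt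
Reagents that add atoms: tert-butyl hydroperoxide CC(C)(C)OO
Why: In this hydroxyl-directed vanadium-catalysed epoxidation the 2-substituted allylic alcohol reacts through the conformer that avoids 1,2-allylic strain, giving the erythro epoxy alcohol and thereby the R configuration at the future C4.

**Step 10**
Reactants: 14 (4R)-4-benzyl-3-{(2R,3R)-3-hydroxy-2-methyl-3-[(2R)-2-(TBDPS-oxymethyl)oxiran-2-yl]propanoyl}-1,3-oxazolidin-2-one
Product: 15 (1R,2S)-2-methyl-1-[(2R)-2-(TBDPS-oxymethyl)oxiran-2-yl]propane-1,3-diol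
Conditions: LiBH4, H2O (1 equiv), Et2O, 0 °C
Reagents that add atoms: none
Why: Reductive removal of the auxiliary takes C1 to the alcohol level, so that no acyl group is present when the C4 alkoxide is later generated (a C1 carbonyl would be trapped as a γ-lactone).

**Step 11**
Reactants: 15 (1R,2S)-2-methyl-1-[(2R)-2-(TBDPS-oxymethyl)oxiran-2-yl]propane-1,3-diol
Product: 16 (2R)-2-[(1R,2S)-2-methyl-1,3-bis(TES-oxy)propyl]-2-(TBDPS-oxymethyl)oxirane
Conditions: Et3SiCl, imidazole, DMAP (cat.), DMF, 0 °C → rt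
Reagents that add atoms: chlorotriethylsilane CC[Si](Cl)(CC)CC
Why: Silylation under non-acidic conditions protects both hydroxyls without opening the epoxide and leaves a primary TES ether that can later be oxidised directly.

**Step 12**
Reactants: 17 prop-2-yn-1-ol
Product: 19 (2Z)-3-iodo-2-methylprop-2-en-1-ol, via Z-alkenylmagnesium alkoxide 18 (not isolated)
Conditions: MeMgBr (3 equiv), CuI (10 mol%), THF, −10 °C → rt; then I2, −10 °C
Reagents that add atoms: methylmagnesium bromide C[Mg]Br; iodine II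
Why: Copper-catalysed anti-carbomagnesiation of the propargylic alkoxide puts methyl on C12 and magnesium on C11 cis to the carbinol carbon, and iodinolysis with retention gives the Z-iodoalkene.

**Step 13**
Reactants: 19 (2Z)-3-iodo-2-methylprop-2-en-1-ol
Product: 20 (2Z)-3-iodo-2-methylprop-2-enal
Conditions: MnO2, CH2Cl2, rt, dark
Reagents that add atoms: none
Why: Neutral MnO2 oxidation of the allylic alcohol gives the enal without Z to E isomerisation.

**Step 14**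
Reactants: 20 (2Z)-3-iodo-2-methylprop-2-enal
Product: 21 (1Z,3S)-1-iodo-2-methylpent-1-en-3-ol
Conditions: Et2Zn, (2S)-(−)-3-exo-morpholinoisoborneol (4 mol%), toluene/hexanes, 0 °C
Reagents that add atoms: diethylzinc CC[Zn]CC
Why: In this amino-alcohol-catalysed asymmetric dialkylzinc addition the zinc aminoalkoxide delivers ethyl to the Si face of the enal (the same sense as with benzaldehyde), which sets C13 as S.

**Step 15**
Reactants: 21 (1Z,3S)-1-iodo-2-methylpent-1-en-3-ol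
Product: 22 (1Z,3S)-2-methyl-1-(4,4,5,5-tetramethyl-1,3,2-dioxaborolan-2-yl)pent-1-en-3-ol
Conditions: B2pin2, PdCl2(PPh3)2 (3 mol%), PPh3, KOPh, toluene, 50 °C
Reagents that add atoms: bis(pinacolato)diboron CC1(C)OB(OC1(C)C)B1OC(C)(C)C(C)(C)O1
Why: Miyaura borylation of the alkenyl iodide with phenoxide as base proceeds with retention of the Z geometry and tolerates the free hydroxyl.

**Step 16**
Reactants: 8 (3S)-5-bromo-3-methylhex-5-en-1-yne; 16 (2R)-2-[(1R,2S)-2-methyl-1,3-bis(TES-oxy)propyl]-2-(TBDPS-oxymethyl)oxirane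
Product: 24 (2S,3R,4R,8S)-10-bromo-2,8-dimethyl-4-(TBDPS-oxymethyl)-1,3-bis(TES-oxy)undec-10-en-6-yn-4-ol, via lithium acetylide 23 (not isolated)
Conditions: n-BuLi (0.95 equiv per 8), THF, −78 °C; BF3·OEt2; then 16, −78 °C
Reagents that add atoms: none
Why: In this Yamaguchi–Hirao alkynylation the BF3-activated epoxide is opened by the acetylide at its unsubstituted CH2 (C5), so the C5–C6 bond forms and the C4 configuration is untouched.

**Step 17**
Reactants: 24 (2S,3R,4R,8S)-10-bromo-2,8-dimethyl-4-(TBDPS-oxymethyl)-1,3-bis(TES-oxy)undec-10-en-6-yn-4-ol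
Product: 27 (2S,3R,4R,6E,8S)-10-bromo-6-iodo-2,8-dimethyl-4-(TBDPS-oxymethyl)-1,3-bis(TES-oxy)undeca-6,10-dien-4-ol, via lithium alkoxide 25 (not isolated), via oxazirconacycle 26 (not isolated)
Conditions: MeLi (1.05 equiv), THF, −78 → 0 °C; Cp2Zr(H)Cl (2 equiv), THF, rt; then I2, −78 → 0 °C
Reagents that add atoms: iodine II
Why: In this alkoxide-directed Schwartz hydrozirconation the homopropargylic alkoxide delivers Zr–H syn with zirconium on the proximal carbon C6 (five-membered chelate), and iodinolysis with retention leaves iodine cis to H-7, so C5 and C8 are cis.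

**Step 18**
Reactants: 27 (2S,3R,4R,6E,8S)-10-bromo-6-iodo-2,8-dimethyl-4-(TBDPS-oxymethyl)-1,3-bis(TES-oxy)undeca-6,10-dien-4-ol
Product: 28 (2S,3R,4R,6E,8S)-10-bromo-6-iodo-2,8-dimethyl-4-(TBDPS-oxymethyl)-1,3,4-tris(TES-oxy)undeca-6,10-diene
Conditions: Et3SiOTf, 2,6-lutidine, CH2Cl2, −78 → 0 °C
Reagents that add atoms: triethylsilyl trifluoromethanesulfonate CC[Si](CC)(CC)OS(=O)(=O)C(F)(F)F
Why: The silyl triflate caps the hindered tertiary hydroxyl, which would otherwise form an oxetane in the copper step and a γ-lactone once C1 becomes an acid.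

**Step 19**
Reactants: 28 (2S,3R,4R,6E,8S)-10-bromo-6-iodo-2,8-dimethyl-4-(TBDPS-oxymethyl)-1,3,4-tris(TES-oxy)undeca-6,10-diene
Product: 29 (2R,3R,4R,6E,8S)-10-bromo-6-iodo-2,8-dimethyl-4-(TBDPS-oxymethyl)-3,4-bis(TES-oxy)undeca-6,10-dienal
Conditions: (COCl)2, DMSO, CH2Cl2, −78 → −30 °C; then Et3N, −78 → 0 °C
Reagents that add atoms: none
Why: Under Swern conditions a primary TES ether is cleaved and oxidised in one operation while secondary and tertiary TES ethers and the TBDPS ether survive, giving the C1 aldehyde directly.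

**Step 20**
Reactants: 29 (2R,3R,4R,6E,8S)-10-bromo-6-iodo-2,8-dimethyl-4-(TBDPS-oxymethyl)-3,4-bis(TES-oxy)undeca-6,10-dienal
Product: 30 (2R,3R,4R,6E,8S)-10-bromo-6-iodo-2,8-dimethyl-4-(TBDPS-oxymethyl)-3,4-bis(TES-oxy)undeca-6,10-dienoic acid
Conditions: NaClO2, NaH2PO4, 2-methylbut-2-ene, t-BuOH/H2O, 0 °C → rt
Reagents that add atoms: sodium chlorite [Na+].[O-]Cl=O
Why: The Pinnick oxidation is placed before the enol ether exists, so its mildly acidic medium harms nothing and the α-stereocentre is not epimerised.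

**Step 21**
Reactants: 30 (2R,3R,4R,6E,8S)-10-bromo-6-iodo-2,8-dimethyl-4-(TBDPS-oxymethyl)-3,4-bis(TES-oxy)undeca-6,10-dienoic acid
Product: 31 (2R,3R,4R,6E,8S)-10-bromo-6-methoxy-2,8-dimethyl-4-(TBDPS-oxymethyl)-3,4-bis(TES-oxy)undeca-6,10-dienoic acid
Conditions: MeOH, CuI (20 mol%), 3,4,7,8-tetramethyl-1,10-phenanthroline (40 mol%), Cs2CO3 (3 equiv), toluene, 80 °C; pH 7 buffer work-up, used at once as the triethylammonium salt
Reagents that add atoms: methanol CO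
Why: Copper-catalysed Ullmann-type C–O coupling of alkenyl iodides is stereoretentive and favours iodide over the 2-bromoalkene, and the carboxylate form of C1 keeps C2 from enolising, so the methoxy group ends up cis to H-7.

**Step 22**
Reactants: 31 (2R,3R,4R,6E,8S)-10-bromo-6-methoxy-2,8-dimethyl-4-(TBDPS-oxymethyl)-3,4-bis(TES-oxy)undeca-6,10-dienoic acid; 22 (1Z,3S)-2-methyl-1-(4,4,5,5-tetramethyl-1,3,2-dioxaborolan-2-yl)pent-1-en-3-ol
Product: 32 (2R,3R,4R,6E,8S,11Z,13S)-13-hydroxy-6-methoxy-2,8,12-trimethyl-10-methylidene-4-(TBDPS-oxymethyl)-3,4-bis(TES-oxy)pentadeca-6,11-dienoic acid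
Conditions: Pd(dppf)Cl2 (10 mol%), aq. K3PO4, THF, 45 °C, degassed
Reagents that add atoms: none
Why: Suzuki–Miyaura coupling joins the 2-bromoalkene and the Z-alkenylboronate with retention at both partners under basic conditions that the enol ether tolerates, forming the C10–C11 bond of the 2-substituted diene.

**Step 23**
Reactants: 32 (2R,3R,4R,6E,8S,11Z,13S)-13-hydroxy-6-methoxy-2,8,12-trimethyl-10-methylidene-4-(TBDPS-oxymethyl)-3,4-bis(TES-oxy)pentadeca-6,11-dienoic acid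
Product: 34 (3R,4R,5R,7E,9S,12Z,14S)-14-ethyl-7-methoxy-3,9,13-trimethyl-11-methylidene-5-(TBDPS-oxymethyl)-4,5-bis(TES-oxy)-1-oxacyclotetradeca-7,12-dien-2-one, via mixed anhydride 33 (not isolated)
Conditions: 2,4,6-Cl3C6H2COCl, Et3N, THF, rt; then slow addition to DMAP, toluene, 60 °C, about 1 mM
Reagents that add atoms: none
Why: In this Yamaguchi macrolactonisation C13–OH is the only free hydroxyl, so the DMAP-activated mixed anhydride closes the 14-membered ring under basic, high-dilution conditions that spare the enol ether.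

**Step 24**
Reactants: 34 (3R,4R,5R,7E,9S,12Z,14S)-14-ethyl-7-methoxy-3,9,13-trimethyl-11-methylidene-5-(TBDPS-oxymethyl)-4,5-bis(TES-oxy)-1-oxacyclotetradeca-7,12-dien-2-one
Product: 35 (3R,4R,5R,7E,9S,12Z,14S)-14-ethyl-4-hydroxy-7-methoxy-3,9,13-trimethyl-11-methylidene-5-(TBDPS-oxymethyl)-5-(TES-oxy)-1-oxacyclotetradeca-7,12-dien-2-one
Conditions: HF·pyridine, excess pyridine, THF, 0 °C
Reagents that add atoms: none
Why: Pyridine-buffered HF removes the secondary TES ether selectively, because the tertiary TES ether is more hindered and the TBDPS ether is far more stable to these conditions.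

**Step 25**
Reactants: 35 (3R,4R,5R,7E,9S,12Z,14S)-14-ethyl-4-hydroxy-7-methoxy-3,9,13-trimethyl-11-methylidene-5-(TBDPS-oxymethyl)-5-(TES-oxy)-1-oxacyclotetradeca-7,12-dien-2-one
Product: 36 (3R,5R,7E,9S,12Z,14S)-14-ethyl-7-methoxy-3,9,13-trimethyl-11-methylidene-5-(TBDPS-oxymethyl)-5-(TES-oxy)-1-oxacyclotetradeca-7,12-diene-2,4-dione
Conditions: Dess–Martin periodinane, pyridine, CH2Cl2, 0 °C → rt
Reagents that add atoms: none
Why: Buffered Dess–Martin oxidation converts the C3 carbinol into the β-keto lactone under non-enolising conditions, so the C2 configuration set in step 8 is kept.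

**Step 26**
Reactants: 36 (3R,5R,7E,9S,12Z,14S)-14-ethyl-7-methoxy-3,9,13-trimethyl-11-methylidene-5-(TBDPS-oxymethyl)-5-(TES-oxy)-1-oxacyclotetradeca-7,12-diene-2,4-dione
Product: 37 (3R,5R,7E,9S,12Z,14S)-14-ethyl-5-hydroxy-5-(hydroxymethyl)-7-methoxy-3,9,13-trimethyl-11-methylidene-1-oxacyclotetradeca-7,12-diene-2,4-dione
Conditions: Bu4NF, AcOH (1:1), THF, 0 °C → rt
Reagents that add atoms: none
Why: Acetic-acid-buffered fluoride removes the α-keto tertiary TES ether and the primary TBDPS ether near neutrality, which protects the enol ether from acid and the β-keto lactone from base.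

**Compound list**
1 | propanoyl chloride | CCC(=O)Cl | starting material
2 | (4R)-4-benzyl-3-propanoyl-1,3-oxazolidin-2-one | CCC(=O)N1[C@H](Cc2ccccc2)COC1=O | intermediate
3 | 2,3-dibromoprop-1-ene | C=C(Br)CBr | starting material
4 | sodium Z-enolate of 2 | C/C=C(\[O-])N1[C@H](Cc2ccccc2)COC1=O.[Na+] | intermediate
5 | (4R)-4-benzyl-3-[(2S)-4-bromo-2-methylpent-4-enoyl]-1,3-oxazolidin-2-one | C=C(Br)C[C@H](C)C(=O)N1[C@H](Cc2ccccc2)COC1=O | intermediate
6 | (2S)-4-bromo-2-methylpent-4-en-1-ol | C=C(Br)C[C@H](C)CO | intermediate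
7 | (2S)-4-bromo-2-methylpent-4-enal | C=C(Br)C[C@H](C)C=O | intermediate
8 | (3S)-5-bromo-3-methylhex-5-en-1-yne (fragment 1, C6–C10) | C=C(Br)C[C@H](C)C#C | intermediate
9 | 2-methylidenepropane-1,3-diol | C=C(CO)CO | starting material
10 | 2-(TBDPS-oxymethyl)prop-2-en-1-ol | C=C(CO)CO[Si](c1ccccc1)(c1ccccc1)C(C)(C)C | intermediate
11 | 2-(TBDPS-oxymethyl)prop-2-enal | C=C(C=O)CO[Si](c1ccccc1)(c1ccccc1)C(C)(C)C | intermediate
12 | dibutylboron Z-enolate of 2 | C/C=C(\OB(CCCC)CCCC)N1[C@H](Cc2ccccc2)COC1=O | intermediate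
13 | (4R)-4-benzyl-3-[(2R,3R)-3-hydroxy-2-methyl-4-(TBDPS-oxymethyl)pent-4-enoyl]-1,3-oxazolidin-2-one | O=C(N1[C@H](Cc2ccccc2)COC1=O)[C@H](C)[C@@H](O)C(=C)CO[Si](c1ccccc1)(c1ccccc1)C(C)(C)C | intermediate
14 | (4R)-4-benzyl-3-{(2R,3R)-3-hydroxy-2-methyl-3-[(2R)-2-(TBDPS-oxymethyl)oxiran-2-yl]propanoyl}-1,3-oxazolidin-2-one | O=C(N1[C@H](Cc2ccccc2)COC1=O)[C@H](C)[C@@H](O)[C@]1(CO[Si](c2ccccc2)(c2ccccc2)C(C)(C)C)CO1 | intermediate
15 | (1R,2S)-2-methyl-1-[(2R)-2-(TBDPS-oxymethyl)oxiran-2-yl]propane-1,3-diol | OC[C@H](C)[C@@H](O)[C@]1(CO[Si](c2ccccc2)(c2ccccc2)C(C)(C)C)CO1 | intermediate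
16 | (2R)-2-[(1R,2S)-2-methyl-1,3-bis(TES-oxy)propyl]-2-(TBDPS-oxymethyl)oxirane (fragment 2, C1–C5) | CC[Si](CC)(CC)OC[C@H](C)[C@@H](O[Si](CC)(CC)CC)[C@]1(CO[Si](c2ccccc2)(c2ccccc2)C(C)(C)C)CO1 | intermediate
17 | prop-2-yn-1-ol | C#CCO | starting material
18 | Z-alkenylmagnesium alkoxide from 17 | Br[Mg]OC/C(C)=C\[Mg]Br | intermediate
19 | (2Z)-3-iodo-2-methylprop-2-en-1-ol | OC/C(C)=C\I | intermediate
20 | (2Z)-3-iodo-2-methylprop-2-enal | O=C/C(C)=C\I | intermediate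
21 | (1Z,3S)-1-iodo-2-methylpent-1-en-3-ol | CC[C@H](O)/C(C)=C\I | intermediate
22 | (1Z,3S)-2-methyl-1-(4,4,5,5-tetramethyl-1,3,2-dioxaborolan-2-yl)pent-1-en-3-ol (fragment 3, C11–C13) | CC[C@H](O)/C(C)=C\B1OC(C)(C)C(C)(C)O1 | intermediate
23 | lithium acetylide of 8 | [Li]C#C[C@@H](C)CC(Br)=C | intermediate
24 | (2S,3R,4R,8S)-10-bromo-2,8-dimethyl-4-(TBDPS-oxymethyl)-1,3-bis(TES-oxy)undec-10-en-6-yn-4-ol | CC[Si](CC)(CC)OC[C@H](C)[C@@H](O[Si](CC)(CC)CC)[C@](O)(CO[Si](c1ccccc1)(c1ccccc1)C(C)(C)C)CC#C[C@@H](C)CC(Br)=C | intermediate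
25 | lithium alkoxide of 24 | CC[Si](CC)(CC)OC[C@H](C)[C@@H](O[Si](CC)(CC)CC)[C@]([O-])(CO[Si](c1ccccc1)(c1ccccc1)C(C)(C)C)CC#C[C@@H](C)CC(Br)=C.[Li+] | intermediate
26 | oxazirconacycle (Cp2Zr bridging O-4 and C6, exocyclic C6=C7) | CC[Si](CC)(CC)OC[C@H](C)[C@@H](O[Si](CC)(CC)CC)[C@]1(CO[Si](c2ccccc2)(c2ccccc2)C(C)(C)C)C/C(=C\[C@@H](C)CC(Br)=C)[Zr](C2C=CC=C2)(C2C=CC=C2)O1 | intermediate
27 | (2S,3R,4R,6E,8S)-10-bromo-6-iodo-2,8-dimethyl-4-(TBDPS-oxymethyl)-1,3-bis(TES-oxy)undeca-6,10-dien-4-ol | CC[Si](CC)(CC)OC[C@H](C)[C@@H](O[Si](CC)(CC)CC)[C@](O)(CO[Si](c1ccccc1)(c1ccccc1)C(C)(C)C)C/C(I)=C\[C@@H](C)CC(Br)=C | intermediate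
28 | (2S,3R,4R,6E,8S)-10-bromo-6-iodo-2,8-dimethyl-4-(TBDPS-oxymethyl)-1,3,4-tris(TES-oxy)undeca-6,10-diene | CC[Si](CC)(CC)OC[C@H](C)[C@@H](O[Si](CC)(CC)CC)[C@](O[Si](CC)(CC)CC)(CO[Si](c1ccccc1)(c1ccccc1)C(C)(C)C)C/C(I)=C\[C@@H](C)CC(Br)=C | intermediate
29 | (2R,3R,4R,6E,8S)-10-bromo-6-iodo-2,8-dimethyl-4-(TBDPS-oxymethyl)-3,4-bis(TES-oxy)undeca-6,10-dienal | O=C[C@H](C)[C@@H](O[Si](CC)(CC)CC)[C@](O[Si](CC)(CC)CC)(CO[Si](c1ccccc1)(c1ccccc1)C(C)(C)C)C/C(I)=C\[C@@H](C)CC(Br)=C | intermediate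
30 | (2R,3R,4R,6E,8S)-10-bromo-6-iodo-2,8-dimethyl-4-(TBDPS-oxymethyl)-3,4-bis(TES-oxy)undeca-6,10-dienoic acid | OC(=O)[C@H](C)[C@@H](O[Si](CC)(CC)CC)[C@](O[Si](CC)(CC)CC)(CO[Si](c1ccccc1)(c1ccccc1)C(C)(C)C)C/C(I)=C\[C@@H](C)CC(Br)=C | intermediate
31 | (2R,3R,4R,6E,8S)-10-bromo-6-methoxy-2,8-dimethyl-4-(TBDPS-oxymethyl)-3,4-bis(TES-oxy)undeca-6,10-dienoic acid | OC(=O)[C@H](C)[C@@H](O[Si](CC)(CC)CC)[C@](O[Si](CC)(CC)CC)(CO[Si](c1ccccc1)(c1ccccc1)C(C)(C)C)C/C(OC)=C\[C@@H](C)CC(Br)=C | intermediate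
32 | (2R,3R,4R,6E,8S,11Z,13S)-13-hydroxy-6-methoxy-2,8,12-trimethyl-10-methylidene-4-(TBDPS-oxymethyl)-3,4-bis(TES-oxy)pentadeca-6,11-dienoic acid | OC(=O)[C@H](C)[C@@H](O[Si](CC)(CC)CC)[C@](O[Si](CC)(CC)CC)(CO[Si](c1ccccc1)(c1ccccc1)C(C)(C)C)C/C(OC)=C\[C@@H](C)CC(=C)/C=C(/C)[C@H](CC)O | intermediate
33 | mixed 2,4,6-trichlorobenzoic anhydride of 32 | O=C(OC(=O)c1c(Cl)cc(Cl)cc1Cl)[C@H](C)[C@@H](O[Si](CC)(CC)CC)[C@](O[Si](CC)(CC)CC)(CO[Si](c1ccccc1)(c1ccccc1)C(C)(C)C)C/C(OC)=C\[C@@H](C)CC(=C)/C=C(/C)[C@H](CC)O | intermediate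
34 | (3R,4R,5R,7E,9S,12Z,14S)-14-ethyl-7-methoxy-3,9,13-trimethyl-11-methylidene-5-(TBDPS-oxymethyl)-4,5-bis(TES-oxy)-1-oxacyclotetradeca-7,12-dien-2-one | C=C1/C=C(/C)[C@H](CC)OC(=O)[C@H](C)[C@@H](O[Si](CC)(CC)CC)[C@](O[Si](CC)(CC)CC)(CO[Si](c2ccccc2)(c2ccccc2)C(C)(C)C)C/C(OC)=C\[C@@H](C)C1 | intermediate
35 | (3R,4R,5R,7E,9S,12Z,14S)-14-ethyl-4-hydroxy-7-methoxy-3,9,13-trimethyl-11-methylidene-5-(TBDPS-oxymethyl)-5-(TES-oxy)-1-oxacyclotetradeca-7,12-dien-2-one | C=C1/C=C(/C)[C@H](CC)OC(=O)[C@H](C)[C@@H](O)[C@](O[Si](CC)(CC)CC)(CO[Si](c2ccccc2)(c2ccccc2)C(C)(C)C)C/C(OC)=C\[C@@H](C)C1 | intermediate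
36 | (3R,5R,7E,9S,12Z,14S)-14-ethyl-7-methoxy-3,9,13-trimethyl-11-methylidene-5-(TBDPS-oxymethyl)-5-(TES-oxy)-1-oxacyclotetradeca-7,12-diene-2,4-dione | C=C1/C=C(/C)[C@H](CC)OC(=O)[C@H](C)C(=O)[C@](O[Si](CC)(CC)CC)(CO[Si](c2ccccc2)(c2ccccc2)C(C)(C)C)C/C(OC)=C\[C@@H](C)C1 | intermediate
37 | (3R,5R,7E,9S,12Z,14S)-14-ethyl-5-hydroxy-5-(hydroxymethyl)-7-methoxy-3,9,13-trimethyl-11-methylidene-1-oxacyclotetradeca-7,12-diene-2,4-dione | C=C1/C=C(/C)[C@H](CC)OC(=O)[C@H](C)C(=O)[C@](O)(CO)C/C(OC)=C\[C@@H](C)C1 | target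

**Totals**
Total step count: 26.
Longest linear sequence: 17 steps (steps 6–11, then 16–26), which is 65 % of the total.

**Steps most likely to fail**

Step 17 (directed hydrozirconation–iodination). The regiochemistry depends on delivery by the lithium alkoxide, and Cp2Zr(H)Cl may also attack the 2-bromoalkene. The fallback sets out from 24 and comes back at 27. The tertiary hydroxyl of 24 is silylated with 1,1,3,3-tetramethyldisilazane to give the dimethylsilyl ether F1. Pt2[(CH2=CHSiMe2)2O]3 (Karstedt catalyst, zerovalent platinum) in THF at rt then effects intramolecular syn 5-exo-dig hydrosilylation to the E-alkylidene oxasilolane F2, with silicon on C6 cis to H-7. Iododesilylation with N-iodosuccinimide in MeCN at 0 °C (retention), followed by K2CO3/MeOH to cleave the remaining Si–O bond, gives 27.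

Step 21 (copper-catalysed methoxylation). The iodide sits next to a quaternary centre, and the 2-bromoalkene could compete at 80 °C. The fallback sets out from 30 and comes back at 31. Iodide-selective Miyaura borylation (B2pin2, PdCl2(PPh3)2, KOPh, toluene, 50 °C) gives the alkenylboronate F3. Chan–Lam–Evans etherification (Cu(OAc)2, Et3N, MeOH, air, molecular sieves, rt) then replaces boron by methoxy with retention at room temperature.

Step 23 (macrolactonisation). The heavily silylated seco acid may oligomerise or epimerise at C2 through a ketene before the ring closes. The fallback sets out from 31 and boronate 22 and comes back at 34, replacing steps 22 and 23. Acid 31 is esterified with the hydroxyl of 22 (2,4,6-Cl3C6H2COCl, Et3N, DMAP, toluene, rt) to give the ester F4. The ring is then closed at C10–C11 by intramolecular Suzuki–Miyaura coupling (Pd(dppf)Cl2, aq. K3PO4, THF, 45 °C, about 1 mM).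

**Further compounds**
F1 | step 17 | (2S,3R,4R,8S)-10-bromo-4-(dimethylsilyloxy)-2,8-dimethyl-4-(TBDPS-oxymethyl)-1,3-bis(TES-oxy)undec-10-en-6-yne | CC[Si](CC)(CC)OC[C@H](C)[C@@H](O[Si](CC)(CC)CC)[C@](O[SiH](C)C)(CO[Si](c1ccccc1)(c1ccccc1)C(C)(C)C)CC#C[C@@H](C)CC(Br)=C
F2 | step 17 | (3E,5R)-3-[(2S)-4-bromo-2-methylpent-4-en-1-ylidene]-2,2-dimethyl-5-[(1R,2S)-2-methyl-1,3-bis(TES-oxy)propyl]-5-(TBDPS-oxymethyl)-1,2-oxasilolane | CC[Si](CC)(CC)OC[C@H](C)[C@@H](O[Si](CC)(CC)CC)[C@]1(CO[Si](c2ccccc2)(c2ccccc2)C(C)(C)C)C/C(=C\[C@@H](C)CC(Br)=C)[Si](C)(C)O1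
F3 | step 21 | (2R,3R,4R,6Z,8S)-10-bromo-2,8-dimethyl-6-(4,4,5,5-tetramethyl-1,3,2-dioxaborolan-2-yl)-4-(TBDPS-oxymethyl)-3,4-bis(TES-oxy)undeca-6,10-dienoic acid | OC(=O)[C@H](C)[C@@H](O[Si](CC)(CC)CC)[C@](O[Si](CC)(CC)CC)(CO[Si](c1ccccc1)(c1ccccc1)C(C)(C)C)C/C(B1OC(C)(C)C(C)(C)O1)=C\[C@@H](C)CC(Br)=C
F4 | step 23 | (1Z,3S)-2-methyl-1-(4,4,5,5-tetramethyl-1,3,2-dioxaborolan-2-yl)pent-1-en-3-yl (2R,3R,4R,6E,8S)-10-bromo-6-methoxy-2,8-dimethyl-4-(TBDPS-oxymethyl)-3,4-bis(TES-oxy)undeca-6,10-dienoate | O=C(O[C@@H](CC)/C(C)=C\B1OC(C)(C)C(C)(C)O1)[C@H](C)[C@@H](O[Si](CC)(CC)CC)[C@](O[Si](CC)(CC)CC)(CO[Si](c1ccccc1)(c1ccccc1)C(C)(C)C)C/C(OC)=C\[C@@H](C)CC(Br)=C
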